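# Proposed synthesis of (2S,3R,4R)-4-(3-hydroxy-4-methoxyphenyl)-6,7-dimethoxy-2,3-dimethyl-3,4-dihydronaphthalen-1(2H)-one (17)

Ring positions are named in tetralone numbering throughout: C1 is the carbonyl carbon, C4 the aryl-bearing carbon, ring A the dimethoxybenzo ring, ring B the carbocycle, ring C the pendant aryl group.

## The problem

Target 17 is a 4-aryl-1-tetralone in which ring B carries three contiguous stereocentres: C2 (S, methyl), C3 (R, methyl) and C4 (R, ring C). The two methyl groups are trans, and the C3 methyl and the C4 aryl are cis. C2 lies next to the C1 carbonyl and can be equilibrated. With the C4 aryl pseudoaxial (away from the peri hydrogen at C5) and the C3 methyl equatorial, only the trans C2 methyl is equatorial, so C3 controls C2 thermodynamically. C3 and C4 cannot be corrected later and must be set kinetically. C4 is a diarylmethine between two electron-rich aryl groups of similar size, which is a poor handle for stereocontrol in an open chain. The free phenol of ring C does not tolerate oxidants or organometallics and needs a mask. Any ring B intermediate at the dihydronaphthalene level with an oxygen at C1 can lose water and become a naphthalene. The C3–C4 bond joins a carbon bearing two aryl groups to a carbon bearing a methyl group. As a C3=C4 double bond it is therefore the product of a reductive coupling of a diaryl ketone with a methyl ketone, and syn addition of H2 to it must give the 3,4-cis relation. The C1 oxygen, 1,3 to C3 across ring B, can direct that addition before it becomes the ketone.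

## Retrosynthesis

**Phenol mask and C2.** Target 17 is traced to its benzyl ether 16 (O–CH2Ph bond). A benzyl ether survives organolithium, low-valent titanium, fluoride and periodinane, and it is removed by hydrogenolysis without touching the methyl ethers. A silyl ether would fall together with the C1 silyl ether and leave a free guaiacol-type phenol in the oxidation. Ketone 16 is traced to its C2 epimer 15 (C2–H bond). This is deliberate: the hydrogenation works best when the C2 methyl is trans to the directing hydroxyl, which makes it cis to the C3 methyl. The forward step only has to equilibrate C2 to the equatorial position.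

**C1 oxidation level and the C3–H and C4–H bonds.** Ketone 15 is traced to carbinol 14, and 14, by removal of the two hydrogens at C3 and C4, to the tetrasubstituted alkene 13. Setting C4 alone (conjugate addition, benzylic protonation) would leave the 3,4 relation to weak 1,2-induction. A syn addition sets both centres at once, and their mutual relation is fixed by the mechanism. Only the face remains to be controlled, and the C1 hydroxyl of 13 does that. Alkene 13 has two stereocentres instead of four. The forward reaction must reduce a hindered diaryl-substituted alkene on the hydroxyl face without dehydrating the benzylic carbinol. Alcohol 13 comes from silyl ether 12 (O–Si bond).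

**C3=C4 double bond.** Alkene 12 is cut at C3=C4 into the two carbonyl groups of diketone 10. The neighbouring cuts are acylation at C1–C8a and cationic closure at C4–C4a. Both require the C2–C4 stereotriad, or at least the C3/C4 pair, in an open chain, and the cationic closure usually gives the trans 3,4 relation. The carbonyl coupling removes C3 and C4 as stereocentres from the precursor altogether. Diketone 10 carries only C1 and C2, which arise together in one crotylation. The forward step must couple the two ketones within the molecule and leave the benzylic C1–O bond alone.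

**Methyl ketone and diaryl ketone.** The methyl ketone of 10 comes from the terminal alkene of 9 (C=O from C=CH2, Wacker oxidation), so the ketone appears only after all organometallic steps. The diaryl ketone of 9 comes from carbinol 8. Carbinol 8 is cut at the C4–C4a bond into aryllithium 7, made from bromide 5, and the purchased aldehyde 6. An N-methoxy-N-methylamide would save the oxidation but costs two steps to prepare. A Friedel–Crafts aroylation would need acid and would face the benzylic silyl ether.

**C1–C2 bond.** Silyl ether 5 comes from alcohol 4, and 4 is cut at C1–C2 into aldehyde 1 and (Z)-crotylboronate 2, through borate 3. Crotylation of the bromoaldehyde before the diaryl ketone is installed avoids an acetal protection and deprotection of the aldehyde. It also avoids an ortho-aroylbenzyl alcohol, which would close to a lactol. The Z boronate gives the syn (1,2) alcohol, which becomes the trans arrangement of C1–O and C2–methyl on ring B. Only the C1 configuration carries the absolute stereochemistry forward.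

## Roads not taken

**Alternative 1:** The cut is at C8a–C1 and C1–C2, with carbon monoxide A2 as C1. Zerovalent palladium inserts into the C8a–I bond of iodo ester A1, A2 inserts, and the ester enolate at C2 captures the aroylpalladium species to give keto ester A3.
- Merits: two bonds and ring B form in one catalytic step. C1 arrives as the ketone, so no dehydration-prone benzylic carbinol appears and no redox adjustment is needed at C1. C3 and C4 are not touched.
- Weak points: the C3/C4 pair, including the diarylmethine, must already exist in open-chain A1, which is the hardest part of the problem. Direct enolate arylation without CO insertion would close a five-membered ring and competes. C2 arrives with an ester, so C-methylation, dealkoxycarbonylation and sulfonate cleavage follow.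
- Comparison: this road is better in redox economy and in the robustness of its intermediates. The chosen plan creates C3 and C4 together from sp2 carbons under a single control element and needs only one crotylation for its open-chain stereochemistry.

**Alternative 2:** The cut is at C4a–C5 and C8–C8a, so ring A is built last. Under Me2AlCl, diene A5 adds to the chiral enone A4 to give the cis-fused adduct A6, which must then lose four hydrogens to become the arene.
- Merits: the route is convergent, the diene delivers the ring A oxygen pattern, and the ring-fusion centres are of no consequence because aromatization removes them. No hindered tetrasubstituted alkene has to be hydrogenated and no low-valent titanium is used.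
- Weak points: all three stereocentres must be present in A4, so the stereochemical problem is only moved into a ring without an arene. Cyclohexenones are sluggish dienophiles and A5 is an acid-labile bis-enol ether. The dehydrogenation of A6 has to spare the epimerizable C2, the benzyl ether and the C4–H bond, which becomes doubly benzylic. Ring A is also cheaper bought as an arene.
- Comparison: this road avoids the two most delicate steps of the chosen plan but is longer and less secure overall.

**Alternative 3:** The cut is at C4–C4a. Zerovalent palladium inserts into the C4a–Br bond of keto ester A8 and the α-aryl ester enolate couples with it, giving A9 with a quaternary C4. C3 comes from the desymmetrization of anhydride A7.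
- Merits: the absolute configuration comes from a cheap prochiral compound by a robust catalytic desymmetrization. Enolate arylation to benzylic quaternary centres is reliable. C1 is a ketone throughout, so nothing can aromatize.
- Weak points: the ester at C4 is a disposable activating group, and a hindered quaternary diarylacetate must be hydrolysed and decarboxylated. C4 is then set by protonation under 1,2-induction from the C3 methyl alone, of uncertain sense and degree. The C2 methyl must still be introduced by enolate alkylation. Ring C has to be attached to the ester in a separate arylation.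
- Comparison: this road has the firmer source of absolute configuration and sturdier intermediates. The chosen plan ties the C3/C4 relation to the syn-addition mechanism instead of a late protonation and needs fewer corrections after ring closure.

Key step: step 6

## Route

Remarks on the chemistry:
- The (S) enantiomer of the phosphoric acid is assumed to direct the crotyl group to the Si face of aldehyde 1, by analogy with the Re-face attack on simple aryl aldehydes under the (R) acid. The configuration of 4 should be confirmed by Mosher ester analysis, and the antipodal acid used if the sense is reversed.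
- 3-Benzyloxy-4-methoxybenzaldehyde (6) is taken as a catalogue compound.

**Step 1**
Reactants: 1 2-bromo-4,5-dimethoxybenzaldehyde; 2 (Z)-crotylboronic acid pinacol ester
Product: 4 (1S,2R)-1-(2-bromo-4,5-dimethoxyphenyl)-2-methylbut-3-en-1-ol, via homoallyl pinacol borate 3 (not isolated)
Conditions: (S)-3,3'-bis(2,4,6-triisopropylphenyl)-1,1'-binaphthyl-2,2'-diyl hydrogen phosphate (5 mol %), toluene, −30 °C; aq. NaHCO3 work-up
Reagents that add atoms: none
Why: Chiral phosphoric acid catalysed crotylboration of an aryl aldehyde; the closed chair transition state turns the Z geometry into the syn (1,2) relation, and the catalyst selects the Si face, which sets C1 as S and with it C2 as R. Borate 3 is hydrolysed on work-up.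

**Step 2**
Reactants: 4 (1S,2R)-1-(2-bromo-4,5-dimethoxyphenyl)-2-methylbut-3-en-1-ol
Product: 5 tert-butyl{[(1S,2R)-1-(2-bromo-4,5-dimethoxyphenyl)-2-methylbut-3-en-1-yl]oxy}dimethylsilane
Conditions: TBSOTf, 2,6-lutidine, CH2Cl2, 0 °C
Reagents that add atoms: tert-butyldimethylsilyl trifluoromethanesulfonate, CC(C)(C)[Si](C)(C)OS(=O)(=O)C(F)(F)F
Why: Silylation of a hindered secondary benzylic alcohol with the silyl triflate and a non-nucleophilic base. The silyl ether withstands the organolithium and low-valent titanium and can later be removed by fluoride without acid.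

**Step 3**
Reactants: 5 tert-butyl{[(1S,2R)-1-(2-bromo-4,5-dimethoxyphenyl)-2-methylbut-3-en-1-yl]oxy}dimethylsilane; 6 3-benzyloxy-4-methoxybenzaldehyde
Product: 8 (3-benzyloxy-4-methoxyphenyl){2-[(1S,2R)-1-(tert-butyldimethylsilyloxy)-2-methylbut-3-en-1-yl]-4,5-dimethoxyphenyl}methanol as a mixture of carbinol epimers, via aryllithium 7 (not isolated)
Conditions: n-BuLi, THF, −78 °C; then 6, −78 °C; H2O quench at −78 °C
Reagents that add atoms: none
Why: Bromine–lithium exchange at −78 °C is faster than any deprotonation, and aryllithium 7 is trapped at once by the aldehyde (1,2-addition) before a 1,4 oxygen-to-carbon silyl shift can set in. The new carbinol centre forms without control and is removed in step 4.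

**Step 4**
Reactants: 8 (3-benzyloxy-4-methoxyphenyl){2-[(1S,2R)-1-(tert-butyldimethylsilyloxy)-2-methylbut-3-en-1-yl]-4,5-dimethoxyphenyl}methanol
Product: 9 (3-benzyloxy-4-methoxyphenyl){2-[(1S,2R)-1-(tert-butyldimethylsilyloxy)-2-methylbut-3-en-1-yl]-4,5-dimethoxyphenyl}methanone
Conditions: MnO2 (excess), CH2Cl2, rt
Reagents that add atoms: none
Why: MnO2 oxidizes the doubly benzylic carbinol selectively under neutral conditions; the silyl ether, terminal alkene and benzyl ether are inert.

**Step 5**
Reactants: 9 (3-benzyloxy-4-methoxyphenyl){2-[(1S,2R)-1-(tert-butyldimethylsilyloxy)-2-methylbut-3-en-1-yl]-4,5-dimethoxyphenyl}methanone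
Product: 10 (3S,4S)-4-[2-(3-benzyloxy-4-methoxybenzoyl)-4,5-dimethoxyphenyl]-4-(tert-butyldimethylsilyloxy)-3-methylbutan-2-one
Conditions: PdCl2 (10 mol %), CuCl (1 equiv), O2 (1 atm), DMF/H2O 7:1, rt
Reagents that add atoms: water, O
Why: Wacker oxidation: Markovnikov hydroxypalladation of the terminal alkene by divalent palladium and β-hydride elimination give the methyl ketone. The medium is close to neutral, so the α-stereocentre and the β-silyloxy group should survive (the change of descriptor at the methyl-bearing carbon is a matter of priorities only).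

**Step 6**
Reactants: 10 (3S,4S)-4-[2-(3-benzyloxy-4-methoxybenzoyl)-4,5-dimethoxyphenyl]-4-(tert-butyldimethylsilyloxy)-3-methylbutan-2-one
Product: 12 tert-butyl{[(1S,2R)-4-(3-benzyloxy-4-methoxyphenyl)-6,7-dimethoxy-2,3-dimethyl-1,2-dihydronaphthalen-1-yl]oxy}dimethylsilane, via titanium pinacolate 11 (not isolated)
Conditions: TiCl3(DME)1.5, Zn–Cu, DME, reflux; 10 added by syringe pump over about 30 h at high dilution; aq. K2CO3 work-up
Reagents that add atoms: none
Why: Low-valent titanium made from TiCl3(DME)1.5 and Zn–Cu transfers electrons first to the more easily reduced diaryl ketone; its titanium-bound ketyl adds to the neighbouring methyl ketone and gives pinacolate 11, which gives up both oxygens to the oxophilic metal at reflux and leaves the C3=C4 alkene. The closest known reaction type is the intramolecular McMurry coupling of keto ketones to cycloalkenes in its mixed diaryl ketone/alkyl ketone form. Ring B closes as a six-membered ring through the new C3–C4 bond, in a 6-exo attack of the C4 ketyl carbon on the C3 carbonyl. No stereocentre is created: the two carbinol carbons of 11 are transient and become sp2, while C1 and C2 are carried through from 10. The step needs intramolecular over intermolecular coupling, which slow addition at high dilution secures. It also needs the benzylic C1–O bond to survive, for which the bulky silyl ether, the aprotic medium and the basic work-up speak. Deoxygenation should not stall at the diol stage, because C4–O cleavage leaves a diaryl-stabilized radical. Partial epimerization at C2 through a titanium enolate would not be fatal, since C2 is reset by equilibration in step 10.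

**Step 7**
Reactants: 12 tert-butyl{[(1S,2R)-4-(3-benzyloxy-4-methoxyphenyl)-6,7-dimethoxy-2,3-dimethyl-1,2-dihydronaphthalen-1-yl]oxy}dimethylsilane
Product: 13 (1S,2R)-4-(3-benzyloxy-4-methoxyphenyl)-6,7-dimethoxy-2,3-dimethyl-1,2-dihydronaphthalen-1-ol
Conditions: Bu4NF, THF, 0 °C to rt
Reagents that add atoms: none
Why: Fluoride cleaves the Si–O bond under basic, non-ionizing conditions, which keeps the benzylic carbinol from ionizing toward the naphthalene.

**Step 8**
Reactants: 13 (1S,2R)-4-(3-benzyloxy-4-methoxyphenyl)-6,7-dimethoxy-2,3-dimethyl-1,2-dihydronaphthalen-1-ol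
Product: 14 (1S,2R,3R,4R)-4-(3-benzyloxy-4-methoxyphenyl)-6,7-dimethoxy-2,3-dimethyl-1,2,3,4-tetrahydronaphthalen-1-ol
Conditions: [Ir(cod)(PCy3)(py)]PF6 (10 mol %, in portions), H2 (1 atm, raised if slow), CH2Cl2, rt
Reagents that add atoms: none
Why: Hydroxyl-directed homogeneous hydrogenation of a cyclic homoallylic alcohol: the cationic iridium centre binds the pseudoaxial C1 hydroxyl and the C3=C4 alkene on the same face and adds both hydrogens there. The C3 methyl and the C4 aryl therefore end up cis to each other and trans to the hydroxyl (3R,4R), and the pseudoaxial C2 methyl on the other face reinforces this choice. This catalyst is among the few that reduce tetrasubstituted alkenes.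

**Step 9**
Reactants: 14 (1S,2R,3R,4R)-4-(3-benzyloxy-4-methoxyphenyl)-6,7-dimethoxy-2,3-dimethyl-1,2,3,4-tetrahydronaphthalen-1-ol
Product: 15 (2R,3R,4R)-4-(3-benzyloxy-4-methoxyphenyl)-6,7-dimethoxy-2,3-dimethyl-3,4-dihydronaphthalen-1(2H)-one
Conditions: Dess–Martin periodinane, CH2Cl2, 0 °C to rt
Reagents that add atoms: none
Why: Dess–Martin oxidation of a secondary benzylic alcohol to the aryl ketone; the directing carbinol has done its work and is erased. C3 and C4 are not affected.

**Step 10**
Reactants: 15 (2R,3R,4R)-4-(3-benzyloxy-4-methoxyphenyl)-6,7-dimethoxy-2,3-dimethyl-3,4-dihydronaphthalen-1(2H)-one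
Product: 16 (2S,3R,4R)-4-(3-benzyloxy-4-methoxyphenyl)-6,7-dimethoxy-2,3-dimethyl-3,4-dihydronaphthalen-1(2H)-one
Conditions: K2CO3 (catalytic), MeOH/THF, rt
Reagents that add atoms: none
Why: Base-mediated epimerization through the C1 enolate: with the C4 aryl pseudoaxial and the C3 methyl equatorial, only the trans C2 methyl can be equatorial, so the equilibrium should lie well on the side of the (2S) ketone. C3 and C4 are not acidic toward carbonate.

**Step 11**
Reactants: 16 (2S,3R,4R)-4-(3-benzyloxy-4-methoxyphenyl)-6,7-dimethoxy-2,3-dimethyl-3,4-dihydronaphthalen-1(2H)-one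
Product: 17 (2S,3R,4R)-4-(3-hydroxy-4-methoxyphenyl)-6,7-dimethoxy-2,3-dimethyl-3,4-dihydronaphthalen-1(2H)-one
Conditions: H2 (1 atm), 10 % Pd/C, EtOAc, rt
Reagents that add atoms: none
Why: Hydrogenolysis of the aryl benzyl ether over palladium; at 1 atm in ethyl acetate the electron-rich aryl ketone and the methyl ethers should remain.

## Compound list

1 | 2-bromo-4,5-dimethoxybenzaldehyde | COc1cc(Br)c(C=O)cc1OC | starting material
2 | (Z)-crotylboronic acid pinacol ester | C/C=C\CB1OC(C)(C)C(C)(C)O1 | starting material
3 | 2-{[(1S,2R)-1-(2-bromo-4,5-dimethoxyphenyl)-2-methylbut-3-en-1-yl]oxy}-4,4,5,5-tetramethyl-1,3,2-dioxaborolane | COc1cc(Br)c([C@@H](OB2OC(C)(C)C(C)(C)O2)[C@H](C)C=C)cc1OC | intermediate (not isolated)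
4 | (1S,2R)-1-(2-bromo-4,5-dimethoxyphenyl)-2-methylbut-3-en-1-ol | COc1cc(Br)c([C@@H](O)[C@H](C)C=C)cc1OC | intermediate
5 | tert-butyl{[(1S,2R)-1-(2-bromo-4,5-dimethoxyphenyl)-2-methylbut-3-en-1-yl]oxy}dimethylsilane | COc1cc(Br)c([C@@H](O[Si](C)(C)C(C)(C)C)[C@H](C)C=C)cc1OC | intermediate
6 | 3-benzyloxy-4-methoxybenzaldehyde | COc1ccc(C=O)cc1OCc1ccccc1 | starting material
7 | {2-[(1S,2R)-1-(tert-butyldimethylsilyloxy)-2-methylbut-3-en-1-yl]-4,5-dimethoxyphenyl}lithium | [Li]c1cc(OC)c(OC)cc1[C@@H](O[Si](C)(C)C(C)(C)C)[C@H](C)C=C | intermediate (not isolated)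
8 | (3-benzyloxy-4-methoxyphenyl){2-[(1S,2R)-1-(tert-butyldimethylsilyloxy)-2-methylbut-3-en-1-yl]-4,5-dimethoxyphenyl}methanol, both epimers at the diaryl carbinol | COc1ccc(C(O)c2cc(OC)c(OC)cc2[C@@H](O[Si](C)(C)C(C)(C)C)[C@H](C)C=C)cc1OCc1ccccc1 | intermediate
9 | (3-benzyloxy-4-methoxyphenyl){2-[(1S,2R)-1-(tert-butyldimethylsilyloxy)-2-methylbut-3-en-1-yl]-4,5-dimethoxyphenyl}methanone | COc1ccc(C(=O)c2cc(OC)c(OC)cc2[C@@H](O[Si](C)(C)C(C)(C)C)[C@H](C)C=C)cc1OCc1ccccc1 | intermediate
10 | (3S,4S)-4-[2-(3-benzyloxy-4-methoxybenzoyl)-4,5-dimethoxyphenyl]-4-(tert-butyldimethylsilyloxy)-3-methylbutan-2-one | COc1ccc(C(=O)c2cc(OC)c(OC)cc2[C@@H](O[Si](C)(C)C(C)(C)C)[C@H](C)C(C)=O)cc1OCc1ccccc1 | intermediate (key-step precursor)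
11 | titanium pinacolate, drawn as the dichlorotitanium 3,4-diolate of the (1S,2S)-4-aryl-1-silyloxy-2,3-dimethyltetralin-3,4-diol; C3 and C4 undefined | COc1ccc(C23O[Ti](Cl)(Cl)OC2(C)[C@@H](C)[C@H](O[Si](C)(C)C(C)(C)C)c2cc(OC)c(OC)cc23)cc1OCc1ccccc1 | intermediate (not isolated)
12 | tert-butyl{[(1S,2R)-4-(3-benzyloxy-4-methoxyphenyl)-6,7-dimethoxy-2,3-dimethyl-1,2-dihydronaphthalen-1-yl]oxy}dimethylsilane | COc1ccc(C2=C(C)[C@@H](C)[C@H](O[Si](C)(C)C(C)(C)C)c3cc(OC)c(OC)cc23)cc1OCc1ccccc1 | intermediate (key-step product)
13 | (1S,2R)-4-(3-benzyloxy-4-methoxyphenyl)-6,7-dimethoxy-2,3-dimethyl-1,2-dihydronaphthalen-1-ol | COc1ccc(C2=C(C)[C@@H](C)[C@H](O)c3cc(OC)c(OC)cc23)cc1OCc1ccccc1 | intermediate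
14 | (1S,2R,3R,4R)-4-(3-benzyloxy-4-methoxyphenyl)-6,7-dimethoxy-2,3-dimethyl-1,2,3,4-tetrahydronaphthalen-1-ol | COc1ccc([C@@H]2c3cc(OC)c(OC)cc3[C@@H](O)[C@H](C)[C@@H]2C)cc1OCc1ccccc1 | intermediate
15 | (2R,3R,4R)-4-(3-benzyloxy-4-methoxyphenyl)-6,7-dimethoxy-2,3-dimethyl-3,4-dihydronaphthalen-1(2H)-one | COc1ccc([C@@H]2c3cc(OC)c(OC)cc3C(=O)[C@H](C)[C@@H]2C)cc1OCc1ccccc1 | intermediate
16 | (2S,3R,4R)-4-(3-benzyloxy-4-methoxyphenyl)-6,7-dimethoxy-2,3-dimethyl-3,4-dihydronaphthalen-1(2H)-one | COc1ccc([C@@H]2c3cc(OC)c(OC)cc3C(=O)[C@@H](C)[C@@H]2C)cc1OCc1ccccc1 | intermediate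
17 | (2S,3R,4R)-4-(3-hydroxy-4-methoxyphenyl)-6,7-dimethoxy-2,3-dimethyl-3,4-dihydronaphthalen-1(2H)-one | COc1ccc([C@@H]2c3cc(OC)c(OC)cc3C(=O)[C@@H](C)[C@@H]2C)cc1O | target

## Step count and least certain steps

Total: 11 steps. Longest linear sequence: 11 steps (1 to 17); compounds 2 and 6 are bought.

**Step 6 (key step).** The most likely failure is loss of the C1 silyloxy group by Lewis-acid ionization of the para-methoxy-activated benzylic C–O bond, followed by aromatization of ring B. Less likely are arrest at the pinacol stage or intermolecular coupling. Fallback: the same bond is made in two stages under milder conditions. Diketone 10 is cyclized with SmI2 (THF, −78 °C) by ketyl addition to the cis-3,4-diol F1. F1 is converted with 1,1'-thiocarbonyldiimidazole in hot toluene into the cyclic thiocarbonate F2. Corey–Winter fragmentation of F2 with P(OMe)3 then gives alkene 12, where the route is rejoined.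

**Step 8.** The hindered diaryl-substituted tetrasubstituted alkene may be reduced too slowly, so that the catalyst deactivates. The acidic iridium hydrides may also dehydrate the benzylic carbinol, which would aromatize ring B. Fallback: the hydrogenation is moved before the desilylation and put under steric and catalyst control instead of hydroxyl direction. Silyl ether 12 is hydrogenated with a chiral complex [Ir(cod)(L)]B[3,5-(CF3)2C6H3]4, L = 4-tert-butyl-2-[2-(diphenylphosphanyl)phenyl]-4,5-dihydrooxazole, with both antipodes of L screened. The pseudoaxial C2 methyl blocks the lower face, and syn addition again ensures the 3,4-cis relation. This gives the saturated silyl ether F3, and Bu4NF then leads to 14.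

**Step 5.** Coordination of palladium by the neighbouring oxygen or the allylic branching may erode Markovnikov selectivity, and the β-silyloxy group may be eliminated. Fallback: the alkene of 9 is hydrated by hydrogen-atom transfer (Mukaiyama hydration: Co(acac)2, PhSiH3, O2, i-PrOH), whose regiochemistry follows radical stability. This gives the secondary alcohol F4 as a mixture of carbinol epimers, and Dess–Martin oxidation of F4 gives 10.

**Step 3.** A 1,4 oxygen-to-carbon silyl migration in aryllithium 7, or a silyl shift between the two oxygens after the addition, would scramble the protection pattern. Fallback: the organolithium is avoided altogether. Bromide 5 is coupled with 3-benzyloxy-4-methoxyphenylboronic acid under CO in a carbonylative Suzuki–Miyaura reaction (Pd(OAc)2, di(1-adamantyl)butylphosphine, K2CO3, toluene, 100 °C), which gives ketone 9 directly and also makes step 4 unnecessary.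

**Step 1.** Enantiofacial selectivity may be poor with an electron-rich aldehyde carrying an ortho bromine. Fallback: reagent control in place of catalyst control. Aldehyde 1 is treated with (Z)-crotyldiisopinocampheylborane, made from cis-2-butene, KOt-Bu, n-BuLi and the B-methoxydiisopinocampheylborane antipode that attacks the Si face (expected to be the one derived from (+)-α-pinene). After NaOH/H2O2 work-up this gives 4 directly.

## Further compounds

F1 | step 6 | (1S,2S)-4-(3-benzyloxy-4-methoxyphenyl)-1-(tert-butyldimethylsilyloxy)-6,7-dimethoxy-2,3-dimethyl-1,2,3,4-tetrahydronaphthalene-3,4-diol, cis-diol, C3 and C4 undefined | COc1ccc(C2(O)C(C)(O)[C@@H](C)[C@H](O[Si](C)(C)C(C)(C)C)c3cc(OC)c(OC)cc23)cc1OCc1ccccc1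
F2 | step 6 | cyclic 3,4-thiocarbonate of F1 | COc1ccc(C23OC(=S)OC2(C)[C@@H](C)[C@H](O[Si](C)(C)C(C)(C)C)c2cc(OC)c(OC)cc23)cc1OCc1ccccc1
F3 | step 8 | tert-butyl{[(1S,2R,3R,4R)-4-(3-benzyloxy-4-methoxyphenyl)-6,7-dimethoxy-2,3-dimethyl-1,2,3,4-tetrahydronaphthalen-1-yl]oxy}dimethylsilane | COc1ccc([C@@H]2c3cc(OC)c(OC)cc3[C@@H](O[Si](C)(C)C(C)(C)C)[C@H](C)[C@@H]2C)cc1OCc1ccccc1
F4 | step 5 | (3-benzyloxy-4-methoxyphenyl){2-[(1S,2R)-1-(tert-butyldimethylsilyloxy)-3-hydroxy-2-methylbutyl]-4,5-dimethoxyphenyl}methanone, both epimers at the new carbinol | COc1ccc(C(=O)c2cc(OC)c(OC)cc2[C@@H](O[Si](C)(C)C(C)(C)C)[C@H](C)C(C)O)cc1OCc1ccccc1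
F0 | step 3 | none | none
F0 | step 1 | none | none
A1 | alternative 1 | methyl (3S,4R)-4-(2-iodo-4,5-dimethoxyphenyl)-4-[4-methoxy-3-(methylsulfonyloxy)phenyl]-3-methylbutanoate | COc1ccc([C@H](c2cc(OC)c(OC)cc2I)[C@@H](C)CC(=O)OC)cc1OS(C)(=O)=O
A2 | alternative 1 | carbon monoxide | [C-]#[O+]
A3 | alternative 1 | methyl (2S,3R,4R)-6,7-dimethoxy-4-[4-methoxy-3-(methylsulfonyloxy)phenyl]-3-methyl-1-oxo-1,2,3,4-tetrahydronaphthalene-2-carboxylate | COc1ccc([C@@H]2c3cc(OC)c(OC)cc3C(=O)[C@@H](C(=O)OC)[C@@H]2C)cc1OS(C)(=O)=O
A4 | alternative 2 | (4R,5R,6S)-4-(3-benzyloxy-4-methoxyphenyl)-5,6-dimethylcyclohex-2-en-1-one | COc1ccc([C@@H]2C=CC(=O)[C@@H](C)[C@@H]2C)cc1OCc1ccccc1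
A5 | alternative 2 | 2,3-dimethoxybuta-1,3-diene | C=C(OC)C(OC)=C
A6 | alternative 2 | (2S,3R,4S,4aR,8aR)-4-(3-benzyloxy-4-methoxyphenyl)-6,7-dimethoxy-2,3-dimethyl-3,4,4a,5,8,8a-hexahydronaphthalen-1(2H)-one | COc1ccc([C@@H]2[C@H]3CC(OC)=C(OC)C[C@H]3C(=O)[C@@H](C)[C@@H]2C)cc1OCc1ccccc1
A7 | alternative 3 | 3-methylglutaric anhydride | CC1CC(=O)OC(=O)C1
A8 | alternative 3 | methyl (3S)-2-(3-benzyloxy-4-methoxyphenyl)-5-(2-bromo-4,5-dimethoxyphenyl)-3-methyl-5-oxopentanoate, C2 undefined | COC(=O)C(c1ccc(OC)c(OCc2ccccc2)c1)[C@@H](C)CC(=O)c1cc(OC)c(OC)cc1Br
A9 | alternative 3 | methyl (1R,2S)-1-(3-benzyloxy-4-methoxyphenyl)-6,7-dimethoxy-2-methyl-4-oxo-1,2,3,4-tetrahydronaphthalene-1-carboxylate | COc1ccc([C@@]2(C(=O)OC)c3cc(OC)c(OC)cc3C(=O)C[C@@H]2C)cc1OCc1ccccc1
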